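**Plan**

- Retrosynthesis: the two ring A acetals come off last. Ring B is then taken back to its dihydro level (H2 added across C1–C6) and the depside O4–acyl bond is cut. The resulting cyclohexane-1,3-dione is cut at C1–C6 and C3–C4 into methyl acetoacetate and methyl crotonate. The ring A acid is cut at C–Cl and at the carboxyl carbon back to 2,5-dimethylresorcinol.
- Enabling feature: ring B carries CO2CH3 at C1, OH at C2, the acyloxy group at C4 and CH3 at C6, which is the pattern of a 6-methyl-2,4-dioxocyclohexane-1-carboxylate. At that oxidation level O2 sits in a crowded β-keto ester and O4 is an exposed vinylogous acid, so the two oxygens are told apart before ring B is aromatic.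
- Forward: ring B is closed first as the dione (step 1). Ring A is formylated, chlorinated, protected and oxidised to the acid (steps 2–5). The halves are joined by O4-acylation (step 6), ring B is dehydrogenated to the arene (step 7) and the acetals are removed (step 8).
- Stereochemistry: the target has no stereocentre. The C1/C6 pair created in step 1 is racemic, settles trans and is erased in step 7.

Key step: step 1

Assumption: compounds 3–5 and 14–16 are racemic (one enantiomer drawn), and the tricarbonyl compounds are written as keto tautomers although they are largely enolised.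

**Route**

Step 1
Reactants: 1 methyl acetoacetate; 2 methyl (E)-crotonate
Product: 5 methyl 6-methyl-2,4-dioxocyclohexane-1-carboxylate (racemic trans), via Michael adduct 3 (not isolated), via sodium enolate 4 (not isolated)
Conditions: NaOMe (1.05 equiv), MeOH, reflux; then 2 M HCl, 0 °C
Reagents that add atoms: none
Why: Methoxide deprotonates 1 at C2 and this doubly stabilised carbanion adds in conjugate fashion to 2 (Michael addition, C1–C6 bond) to give 3, after which proton transfer lets the methyl ketone enolate attack the crotonate-derived ester (Claisen condensation of the Dieckmann type, C3–C4 bond) with loss of methoxide. The closest known reaction type is the Michael–Claisen synthesis of dihydroresorcinol carboxylates from acetoacetates and α,β-unsaturated esters. Ring B closes as a six-membered carbocycle by a favoured 6-(enolendo)-exo-trig attack of the enolate on the ester carbonyl, and deprotonation of the new 1,3-dione to enolate 4 pulls all earlier equilibria forward, which is why a full equivalent of NaOMe is used. The two new stereocentres at C1 and C6 are under thermodynamic control, C1 epimerising through its enol to sit trans to the C6 methyl, and both are erased in step 7 so their configuration does not matter. The step needs regiocontrol in both bond formations, and the substrates secure it because only C2 of 1 is a soft stabilised donor and only the ketone methyl can reach the distal ester through a six-membered transition state, the alternatives being four-membered rings. Matching methyl esters in methanol make transesterification degenerate, and cold acidification avoids hydrolysis and decarboxylation of the vinylogous β-keto ester.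

Step 2
Reactants: 6 2,5-dimethylresorcinol
Product: 8 2,4-dihydroxy-3,6-dimethylbenzaldehyde, via aryl iminium chloride 7 (not isolated)
Conditions: POCl3, DMF, 0 °C to rt; then H2O, 50 °C
Reagents that add atoms: N,N-dimethylformamide, CN(C)C=O; water, O
Why: Vilsmeier–Haack formylation, in which the chloroiminium ion attacks the only kind of free ring position of the symmetric resorcinol (C4 and C6 are equivalent, each ortho to one hydroxyl and para to the other) and hydrolysis of iminium 7 gives the aldehyde, whose deactivated ring resists a second formylation.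

Step 3
Reactants: 8 2,4-dihydroxy-3,6-dimethylbenzaldehyde
Product: 9 3-chloro-4,6-dihydroxy-2,5-dimethylbenzaldehyde
Conditions: SO2Cl2 (1.05 equiv), Et2O, 0 °C to rt
Reagents that add atoms: sulfuryl chloride, O=S(=O)(Cl)Cl
Why: Electrophilic aromatic chlorination at the single remaining ring position, which is ortho to one hydroxyl, para to the other and meta to the formyl group, so one equivalent of reagent can only give the 3-chloro compound.

Step 4
Reactants: 9 3-chloro-4,6-dihydroxy-2,5-dimethylbenzaldehyde
Product: 11 3-chloro-4,6-bis(methoxymethoxy)-2,5-dimethylbenzaldehyde, via disodium bisphenoxide 10 (not isolated)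
Conditions: NaH (2.4 equiv), DMF, 0 °C; then MOMCl (2.4 equiv), 0 °C to rt
Reagents that add atoms: chloromethyl methyl ether, COCCl
Why: Williamson-type O-alkylation of the preformed bisphenoxide in a dipolar aprotic solvent, the standard way to force acetal formation on a chelated, doubly ortho-substituted salicylaldehyde hydroxyl, giving acetals that mask both phenols through the acylation and the oxidative steps.

Step 5
Reactants: 11 3-chloro-4,6-bis(methoxymethoxy)-2,5-dimethylbenzaldehyde
Product: 12 3-chloro-4,6-bis(methoxymethoxy)-2,5-dimethylbenzoic acid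
Conditions: NaClO2, NaH2PO4, 2-methyl-2-butene, t-BuOH/H2O, rt
Reagents that add atoms: sodium chlorite, [Na+].[O-]Cl=O
Why: Pinnick oxidation converts even doubly ortho-substituted aryl aldehydes to acids at pH 3–4, where the acetals are stable, and the fully substituted ring offers no position for the scavenged hypochlorite to chlorinate.

Step 6
Reactants: 12 3-chloro-4,6-bis(methoxymethoxy)-2,5-dimethylbenzoic acid (1.1 equiv); 5 methyl 6-methyl-2,4-dioxocyclohexane-1-carboxylate
Product: 14 methyl 4-{[3-chloro-4,6-bis(methoxymethoxy)-2,5-dimethylbenzoyl]oxy}-6-methyl-2-oxocyclohex-3-ene-1-carboxylate, via acid chloride 13 (not isolated)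
Conditions: 1-chloro-N,N,2-trimethylprop-1-en-1-amine (1.05 equiv), CH2Cl2, 0 °C to rt; then 5, Et3N, DMAP (5 mol%), CH2Cl2, 0 °C
Reagents that add atoms: none
Why: The α-chloroenamine forms acid chloride 13 under neutral conditions without HCl that would endanger the ortho acetal, and O-acylation of the 1,3-dione enolate (enol ester formation) by this doubly ortho-substituted aroyl chloride should go at O4, flanked only by a methylene, instead of O2, screened by C1 and its ester, the O4 ester also being the more stable isomer because its C2 carbonyl stays a hydrogen-bonded β-keto ester enol; the chloroenamine is kept below the amount of acid so none remains to chlorinate the dione, and cold conditions and catalytic DMAP disfavour O-to-C acyl migration.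

Step 7
Reactants: 14 methyl 4-{[3-chloro-4,6-bis(methoxymethoxy)-2,5-dimethylbenzoyl]oxy}-6-methyl-2-oxocyclohex-3-ene-1-carboxylate
Product: 17 methyl 4-{[3-chloro-4,6-bis(methoxymethoxy)-2,5-dimethylbenzoyl]oxy}-2-hydroxy-6-methylbenzoate, via selenide 15 (not isolated), via selenoxide 16 (not isolated)
Conditions: PhSeCl (1.1 equiv), pyridine (1.2 equiv), CH2Cl2, 0 °C; aqueous wash; then 30% H2O2 (excess), CH2Cl2, 0 °C to rt
Reagents that add atoms: none
Why: α-Selenenylation of the β-keto ester at C1, its most acidic C–H, followed by selenoxide syn-elimination is the standard dehydrogenation of cyclic β-dicarbonyl compounds; selenium should enter anti to the C6 methyl and therefore cis to H6 as the syn-elimination requires, and the cross-conjugated cyclohexadienone so formed is the keto tautomer of the salicylate and enolises at once to the arene, leaving the aryl ester, the acetals and the aryl chloride untouched.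

Step 8
Reactants: 17 methyl 4-{[3-chloro-4,6-bis(methoxymethoxy)-2,5-dimethylbenzoyl]oxy}-2-hydroxy-6-methylbenzoate
Product: 18 methyl 4-[(3-chloro-4,6-dihydroxy-2,5-dimethylbenzoyl)oxy]-2-hydroxy-6-methylbenzoate (CNP0171762.0)
Conditions: HCl (1.25 M in MeOH), rt
Reagents that add atoms: none
Why: Acid-catalysed acetal exchange with methanol removes both aryl methoxymethyl ethers as dimethoxymethane at room temperature, while the depside ester (a doubly ortho-substituted benzoate) and the chelated methyl ester are slow to transesterify under these conditions.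

**Compound list**

1 | methyl acetoacetate | COC(=O)CC(C)=O | starting material
2 | methyl (E)-crotonate | C/C=C/C(=O)OC | starting material
3 | dimethyl 2-acetyl-3-methylpentanedioate (Michael adduct, diastereomer mixture, not isolated) | COC(=O)CC(C)C(C(C)=O)C(=O)OC | intermediate
4 | sodium enolate of 5 (not isolated) | COC(=O)[C@@H]1[C@@H](C)CC(=O)C=C1[O-].[Na+] | intermediate
5 | methyl 6-methyl-2,4-dioxocyclohexane-1-carboxylate (racemic trans) | COC(=O)[C@@H]1[C@@H](C)CC(=O)CC1=O | intermediate
6 | 2,5-dimethylresorcinol (2,5-dimethylbenzene-1,3-diol) | Cc1cc(O)c(C)c(O)c1 | starting material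
7 | N-[(2,4-dihydroxy-3,6-dimethylphenyl)methylidene]-N-methylmethanaminium chloride (not isolated) | C[N+](C)=Cc1c(C)cc(O)c(C)c1O.[Cl-] | intermediate
8 | 2,4-dihydroxy-3,6-dimethylbenzaldehyde | O=Cc1c(C)cc(O)c(C)c1O | intermediate
9 | 3-chloro-4,6-dihydroxy-2,5-dimethylbenzaldehyde | O=Cc1c(C)c(Cl)c(O)c(C)c1O | intermediate
10 | disodium 4-chloro-6-formyl-2,5-dimethylbenzene-1,3-diolate (not isolated) | O=Cc1c(C)c(Cl)c([O-])c(C)c1[O-].[Na+].[Na+] | intermediate
11 | 3-chloro-4,6-bis(methoxymethoxy)-2,5-dimethylbenzaldehyde | O=Cc1c(C)c(Cl)c(OCOC)c(C)c1OCOC | intermediate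
12 | 3-chloro-4,6-bis(methoxymethoxy)-2,5-dimethylbenzoic acid | OC(=O)c1c(C)c(Cl)c(OCOC)c(C)c1OCOC | intermediate
13 | 3-chloro-4,6-bis(methoxymethoxy)-2,5-dimethylbenzoyl chloride (not isolated) | ClC(=O)c1c(C)c(Cl)c(OCOC)c(C)c1OCOC | intermediate
14 | methyl 4-{[3-chloro-4,6-bis(methoxymethoxy)-2,5-dimethylbenzoyl]oxy}-6-methyl-2-oxocyclohex-3-ene-1-carboxylate (racemic, ester trans to C6 methyl drawn) | COC(=O)[C@@H]1[C@@H](C)CC(OC(=O)c2c(C)c(Cl)c(OCOC)c(C)c2OCOC)=CC1=O | intermediate
15 | methyl 4-{[3-chloro-4,6-bis(methoxymethoxy)-2,5-dimethylbenzoyl]oxy}-6-methyl-2-oxo-1-(phenylselanyl)cyclohex-3-ene-1-carboxylate (racemic, SePh trans to C6 methyl, not isolated) | COC(=O)[C@@]1([Se]c2ccccc2)[C@@H](C)CC(OC(=O)c2c(C)c(Cl)c(OCOC)c(C)c2OCOC)=CC1=O | intermediate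
16 | corresponding selenoxide, 1-(benzeneseleninyl) compound (racemic, mixed at selenium, not isolated) | COC(=O)[C@@]1([Se](=O)c2ccccc2)[C@@H](C)CC(OC(=O)c2c(C)c(Cl)c(OCOC)c(C)c2OCOC)=CC1=O | intermediate
17 | methyl 4-{[3-chloro-4,6-bis(methoxymethoxy)-2,5-dimethylbenzoyl]oxy}-2-hydroxy-6-methylbenzoate | COC(=O)c1c(C)cc(OC(=O)c2c(C)c(Cl)c(OCOC)c(C)c2OCOC)cc1O | intermediate
18 | methyl 4-[(3-chloro-4,6-dihydroxy-2,5-dimethylbenzoyl)oxy]-2-hydroxy-6-methylbenzoate | COC(=O)c1c(C)cc(OC(=O)c2c(C)c(Cl)c(O)c(C)c2O)cc1O | target

**Count and risks**

Total step count: 8. Longest linear sequence: 7 steps (from 6 through steps 2–8 to 18).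

Steps most likely to fail:

1. Step 6 (fragment union). What may go wrong: acylation of the ambident dione enolate partly at O2, amine-promoted migration of the acyl group from oxygen to C3, or decay of the acid chloride through attack of its ortho acetal oxygen on the acyl carbon before it is trapped. Fallback: the order is changed to aromatise first and esterify second, without an acid chloride. It sets out from 5. Bromine in acetic acid should brominate and dehydrobrominate the ring to methyl 3,5-dibromo-2,4-dihydroxy-6-methylbenzoate F1. Hydrogenolysis (H2, palladium on carbon Pd/C, NaOAc, MeOH) removes both bromines to give methyl 2,4-dihydroxy-6-methylbenzoate F2. Its 2-OH is tied up in a hydrogen bond to the ester, so carbodiimide esterification with acid 12 (DCC, catalytic DMAP, CH2Cl2) should take place at the free 4-OH. The fallback comes back to the route at 17, with steps 6 and 7 bypassed.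

2. Step 7 (aromatisation). What may go wrong: selenenylation on the face that places selenium trans to H6, so that syn-elimination stalls, and over-oxidation of the new phenol by the seleninic acid formed during the peroxide stage. Fallback: direct dehydrogenation by hydride abstraction instead of functionalisation and elimination. It sets out from 14: DDQ in dioxane at 80 °C should remove hydride from C6 of the enolised β-keto ester, and loss of a proton gives the same dienone tautomer with no stereochemical requirement. It comes back at 17 and makes no new compound.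

3. Step 8 (deprotection). What may go wrong: methanolysis of the ester that links the two rings in competition with acetal cleavage, and alkylation of ring B at C3 or C5 by the liberated methoxymethyl cation. Fallback: the phenol protection is changed to benzyl ethers, which are removed under aprotic, non-nucleophilic conditions; hydrogenolysis is avoided because of the aryl chloride. It sets out from 9 and follows the main sequence with the new protecting group:
   - BnBr, K2CO3, DMF, 60 °C should give 4,6-bis(benzyloxy)-3-chloro-2,5-dimethylbenzaldehyde F3.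
   - Pinnick oxidation as in step 5 gives 4,6-bis(benzyloxy)-3-chloro-2,5-dimethylbenzoic acid F4.
   - The α-chloroenamine converts it into 4,6-bis(benzyloxy)-3-chloro-2,5-dimethylbenzoyl chloride F5, which acylates 5 as in step 6 to give the bis-benzyl enol ester F6.
   - PhSeCl/pyridine then H2O2, as in step 7, lead through the bis-benzyl selenide F7 and the bis-benzyl selenoxide F8 to methyl 4-{[4,6-bis(benzyloxy)-3-chloro-2,5-dimethylbenzoyl]oxy}-2-hydroxy-6-methylbenzoate F9.
   - BCl3 and pentamethylbenzene in CH2Cl2 at −78 °C cleave both benzyl ethers, and the fallback comes back at 18.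

Further compounds
F1 | step 6 | methyl 3,5-dibromo-2,4-dihydroxy-6-methylbenzoate | COC(=O)c1c(C)c(Br)c(O)c(Br)c1O
F2 | step 6 | methyl 2,4-dihydroxy-6-methylbenzoate (methyl orsellinate) | COC(=O)c1c(C)cc(O)cc1O
F0 | step 7 | none | none
F3 | step 8 | 4,6-bis(benzyloxy)-3-chloro-2,5-dimethylbenzaldehyde | O=Cc1c(C)c(Cl)c(OCc2ccccc2)c(C)c1OCc1ccccc1
F4 | step 8 | 4,6-bis(benzyloxy)-3-chloro-2,5-dimethylbenzoic acid | OC(=O)c1c(C)c(Cl)c(OCc2ccccc2)c(C)c1OCc1ccccc1
F5 | step 8 | 4,6-bis(benzyloxy)-3-chloro-2,5-dimethylbenzoyl chloride | ClC(=O)c1c(C)c(Cl)c(OCc2ccccc2)c(C)c1OCc1ccccc1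
F6 | step 8 | methyl 4-{[4,6-bis(benzyloxy)-3-chloro-2,5-dimethylbenzoyl]oxy}-6-methyl-2-oxocyclohex-3-ene-1-carboxylate (racemic) | COC(=O)[C@@H]1[C@@H](C)CC(OC(=O)c2c(C)c(Cl)c(OCc3ccccc3)c(C)c2OCc2ccccc2)=CC1=O
F7 | step 8 | methyl 4-{[4,6-bis(benzyloxy)-3-chloro-2,5-dimethylbenzoyl]oxy}-6-methyl-2-oxo-1-(phenylselanyl)cyclohex-3-ene-1-carboxylate (racemic, SePh trans to C6 methyl) | COC(=O)[C@@]1([Se]c2ccccc2)[C@@H](C)CC(OC(=O)c2c(C)c(Cl)c(OCc3ccccc3)c(C)c2OCc2ccccc2)=CC1=O
F8 | step 8 | selenoxide of F7 (racemic, mixed at selenium) | COC(=O)[C@@]1([Se](=O)c2ccccc2)[C@@H](C)CC(OC(=O)c2c(C)c(Cl)c(OCc3ccccc3)c(C)c2OCc2ccccc2)=CC1=O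
F9 | step 8 | methyl 4-{[4,6-bis(benzyloxy)-3-chloro-2,5-dimethylbenzoyl]oxy}-2-hydroxy-6-methylbenzoate | COC(=O)c1c(C)cc(OC(=O)c2c(C)c(Cl)c(OCc3ccccc3)c(C)c2OCc2ccccc2)cc1O
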